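**Retrosynthetic overview** (flavone numbering; piperidine atoms primed)
1. Ring C is formed last: target ⇐ 5,7-di-O-methyl flavone (ether cleavage) ⇐ Baker–Venkataraman sequence on a 2-hydroxyacetophenone, itself from Friedel–Crafts acetylation and debenzylation of (R)-2-(4-benzyloxy-2,6-dimethoxyphenyl)-1-methylpiperidine.
2. That piperidine ⇐ its 5',5'-diester (saponification/decarboxylation, then radical decarboxylation), which is cut at N1'–C2' and C5'–C6' into a racemic 2-arylcyclobutane-1,1-diester and N-methylmethanimine: an enantioconvergent Lewis-acid (4+2) annulation.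
3. The cyclobutane ⇐ polar (2+2) of 4-benzyloxy-2,6-dimethoxystyrene with dimethyl methylidenemalonate; the styrene ⇐ 4-hydroxy-2,6-dimethoxybenzaldehyde.
4. Feature used: C2' is bonded to C6 of ring A, which is ortho to the oxygens on C5 and C7 and para to O1 on C8a, so positive charge at C2' is strongly stabilised and a strained ring attached there opens at that carbon to accept N1'.
5. Ring order: ring A bought; cyclobutane (temporary); piperidine; pyranone ring C, with ring B delivered by benzoyl chloride.

Key step: step 5

Assumption: the sense of induction of the magnesium–pybox catalyst in step 5 cannot be predicted with certainty. The route is written with (S,S)-tBu-pybox as the ligand that should deliver (R)-9; the (R,R)-ligand is to be used instead if the configurational assignment of 9 requires it.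

**Step 1**
Reactants: 1 4-hydroxy-2,6-dimethoxybenzaldehyde
Product: 2 4-(benzyloxy)-2,6-dimethoxybenzaldehyde
Conditions: BnBr, K2CO3, DMF, rt
Reagents that add atoms: benzyl bromide, BrCc1ccccc1
Why: Williamson etherification of the only phenol, whose acidity is raised by the para formyl group, so K2CO3 is sufficient.

**Step 2**
Reactants: 2 4-(benzyloxy)-2,6-dimethoxybenzaldehyde
Product: 3 5-(benzyloxy)-2-ethenyl-1,3-dimethoxybenzene
Conditions: Ph3PCH3Br, KOtBu, THF, 0 °C → rt
Reagents that add atoms: methyltriphenylphosphonium bromide, C[P+](c1ccccc1)(c1ccccc1)c1ccccc1.[Br-]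
Why: Wittig methylenation with the non-stabilised ylide, which is reactive enough for the hindered, non-enolisable aldehyde, in a basic medium that spares the acid-sensitive styrene.

**Step 3**
Reactants: 4 dimethyl malonate
Product: 5 dimethyl 2-methylidenepropanedioate
Conditions: (CH2O)n, iPr2NH2+ CF3CO2−, CF3CO2H (cat.), THF, reflux; distilled and used at once
Reagents that add atoms: formaldehyde (as paraformaldehyde), C=O
Why: α-Methylenation by Mannich condensation with the secondary ammonium salt and β-elimination of the amine; the monomer is used fresh because it polymerises.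

**Step 4**
Reactants: 3 5-(benzyloxy)-2-ethenyl-1,3-dimethoxybenzene; 5 dimethyl 2-methylidenepropanedioate
Product: 6 dimethyl 2-[4-(benzyloxy)-2,6-dimethoxyphenyl]cyclobutane-1,1-dicarboxylate (racemic)
Conditions: Yb(OTf)3 (10 mol%), CH2Cl2, −78 → −40 °C; Et3N quench at −40 °C
Reagents that add atoms: none
Why: Lewis-acid-catalysed stepwise polar (2+2) cycloaddition in which the styrene terminus adds in Michael fashion to the chelated methylidenemalonate and the benzylic cation/malonate zwitterion collapses to the four-membered ring, which places the aryl carbon next to the diester carbon; low temperature and the cold amine quench keep the product from re-ionising.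

**Step 5**
Reactants: 6 dimethyl 2-[4-(benzyloxy)-2,6-dimethoxyphenyl]cyclobutane-1,1-dicarboxylate (racemic); 7 1,3,5-trimethyl-1,3,5-triazinane
Product: 9 dimethyl (R)-6-[4-(benzyloxy)-2,6-dimethoxyphenyl]-1-methylpiperidine-3,3-dicarboxylate, via N-methylmethanimine 8 (not isolated)
Conditions: MgI2 (10 mol%), (S,S)-tBu-pybox (12 mol%), 4 Å MS, CH2Cl2, 0 °C → rt; 7 (0.45 equiv) added slowly
Reagents that add atoms: none
Why: Proposed new method: the pybox-bound Mg2+ chelates the geminal diester of 6 and the C1–C2 bond heterolyses with assistance from the 2,4,6-trioxygenated aryl group to a tight benzylic cation/magnesium malonate ion pair that recloses reversibly, so the two enantiomers of 6 interconvert under the reaction conditions. Imine 8, released from 7 by the Lewis acid (or a ring nitrogen of 7 itself, which then sheds two molecules of 8), bonds through nitrogen to the benzylic carbon (N1'–C2'), and the resulting N-methyl methyleneiminium ion is captured by the magnesium malonate in a 6-endo-trig Mannich closure (C5'–C6') that forms the piperidine. The closest known reaction types are Lewis-acid (4+2) annulations of donor–acceptor cyclobutane diesters with imines, aldehydes and triazinane-derived formaldimines, and the MgI2/pybox dynamic kinetic asymmetric (3+2) annulation of aryl cyclopropane diesters with aldimines; the new element is the enantioconvergent use of a cyclobutane with an N-alkyl formaldimine. C2' is the only new stereocentre (C5' carries two identical esters, C6' is a methylene) and its configuration is set in the C–N bond formation by the chiral ligand on the metal that holds the malonate end of the ion pair. The step needs racemisation of 6 to outrun trapping, which the very electron-rich aryl group should secure, and N-attack to beat proton loss from the ion pair to a styrenyl malonate, which the small, strongly nucleophilic imine kept at low concentration and the absence of added base should favour.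

**Step 6**
Reactants: 9 dimethyl (R)-6-[4-(benzyloxy)-2,6-dimethoxyphenyl]-1-methylpiperidine-3,3-dicarboxylate
Product: 11 (3RS,6R)-6-[4-(benzyloxy)-2,6-dimethoxyphenyl]-1-methylpiperidine-3-carboxylic acid (both C3 epimers), via piperidine-3,3-dicarboxylic acid 10 (not isolated)
Conditions: LiOH, THF/MeOH/H2O, rt → 55 °C; HCl to pH 5, evaporate; pyridine, 110 °C
Reagents that add atoms: lithium hydroxide, [Li+].[OH-]
Why: Saponification of both esters followed by thermal decarboxylation of the geminally disubstituted malonic acid through the usual cyclic transition state; nitrogen is protonated in the zwitterion, which shuts off retro-Mannich opening at C5'–C6', C2' has no acidic hydrogen, and the C3 epimers converge in step 7.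

**Step 7**
Reactants: 11 (3RS,6R)-6-[4-(benzyloxy)-2,6-dimethoxyphenyl]-1-methylpiperidine-3-carboxylic acid
Product: 13 (R)-2-[4-(benzyloxy)-2,6-dimethoxyphenyl]-1-methylpiperidine, via Barton ester 12 (not isolated)
Conditions: 1-hydroxypyridine-2(1H)-thione, DCC, DMAP (cat.), CH2Cl2, rt, dark; then Bu3SnH, AIBN (cat.), PhH, 80 °C
Reagents that add atoms: none
Why: Barton reductive decarboxylation, in which tin-radical attack at sulfur fragments the thiohydroxamate ester to the C5' radical that takes hydrogen from Bu3SnH; a stannane is chosen over a thiol so that no thiyl radical is present to abstract and return the α-amino benzylic hydrogen at C2'.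

**Step 8**
Reactants: 13 (R)-2-[4-(benzyloxy)-2,6-dimethoxyphenyl]-1-methylpiperidine
Product: 14 1-{6-(benzyloxy)-2,4-dimethoxy-3-[(2R)-1-methylpiperidin-2-yl]phenyl}ethan-1-one
Conditions: Ac2O, BF3·OEt2 (3 equiv), CH2Cl2, −20 → 0 °C; aq. NaOH work-up
Reagents that add atoms: acetic anhydride, CC(=O)OC(C)=O
Why: Friedel–Crafts acylation at one of the two equivalent ring positions, each ortho, ortho and para to the three alkoxy groups; nitrogen is held as its BF3 adduct, which prevents ipso attack with loss of an iminium ion, the new ketone deactivates the ring against a second acylation, and the low temperature is meant to avoid cleavage of the methoxy group that ends up flanked by the ketone.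

**Step 9**
Reactants: 14 1-{6-(benzyloxy)-2,4-dimethoxy-3-[(2R)-1-methylpiperidin-2-yl]phenyl}ethan-1-one
Product: 15 1-{6-hydroxy-2,4-dimethoxy-3-[(2R)-1-methylpiperidin-2-yl]phenyl}ethan-1-one
Conditions: H2 (1 atm), 10% Pd/C, EtOAc, rt
Reagents that add atoms: none
Why: Hydrogenolysis of the aryl benzyl ether, which should be much faster than cleavage of the hindered, unprotonated benzylic C2'–N bond or reduction of the di-ortho-substituted aryl ketone; the reaction is stopped after one equivalent of hydrogen.

**Step 10**
Reactants: 15 1-{6-hydroxy-2,4-dimethoxy-3-[(2R)-1-methylpiperidin-2-yl]phenyl}ethan-1-one; 16 benzoyl chloride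
Product: 17 2-acetyl-3,5-dimethoxy-4-[(2R)-1-methylpiperidin-2-yl]phenyl benzoate
Conditions: pyridine, 0 °C → rt
Reagents that add atoms: none
Why: O-acylation of the only phenol under nucleophilic catalysis by pyridine (first stage of the Baker–Venkataraman sequence); the tertiary amine cannot be acylated irreversibly.

**Step 11**
Reactants: 17 2-acetyl-3,5-dimethoxy-4-[(2R)-1-methylpiperidin-2-yl]phenyl benzoate
Product: 19 5,7-dimethoxy-6-[(2R)-1-methylpiperidin-2-yl]-2-phenyl-4H-chromen-4-one, via 1,3-diketone 18 (not isolated)
Conditions: KOtBu (3 equiv), THF, 0 °C → rt; then AcOH, H2SO4, 60 °C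
Reagents that add atoms: none
Why: Baker–Venkataraman rearrangement (intramolecular Claisen attack of the ketone enolate on the neighbouring benzoate) followed by acid-catalysed cyclodehydration of the 2-hydroxyaryl 1,3-diketone to ring C; only the oxygen para to the piperidinyl carbon is free, so ring C closes onto O1–C8a and the piperidine ends at C6, not C8, and nitrogen stays protonated during the acid stage, which protects the C2'–N bond.

**Step 12**
Reactants: 19 5,7-dimethoxy-6-[(2R)-1-methylpiperidin-2-yl]-2-phenyl-4H-chromen-4-one
Product: 20 5,7-dihydroxy-6-[(2R)-1-methylpiperidin-2-yl]-2-phenyl-4H-chromen-4-one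
Conditions: BBr3 (6 equiv), CH2Cl2, −78 °C → rt; MeOH/H2O quench at 0 °C, cold neutral work-up
Reagents that add atoms: none
Why: Lewis-acid cleavage of both aryl methyl ethers by bromide attack on the methyl group of the boron-complexed ether, the C5 ether being assisted by chelation to the C4 carbonyl; nitrogen is tied up as a boron adduct and the work-up is kept cold because the free ortho-hydroxybenzylamine could racemise by reversible retro-Mannich opening on heating.

**Compound list**
1 | 4-hydroxy-2,6-dimethoxybenzaldehyde | COc1cc(O)cc(OC)c1C=O | starting material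
2 | 4-(benzyloxy)-2,6-dimethoxybenzaldehyde | COc1cc(OCc2ccccc2)cc(OC)c1C=O | intermediate
3 | 5-(benzyloxy)-2-ethenyl-1,3-dimethoxybenzene | C=Cc1c(OC)cc(OCc2ccccc2)cc1OC | intermediate
4 | dimethyl malonate | COC(=O)CC(=O)OC | starting material
5 | dimethyl 2-methylidenepropanedioate | C=C(C(=O)OC)C(=O)OC | intermediate
6 | dimethyl 2-[4-(benzyloxy)-2,6-dimethoxyphenyl]cyclobutane-1,1-dicarboxylate (racemic) | COC(=O)C1(C(=O)OC)CCC1c1c(OC)cc(OCc2ccccc2)cc1OC | intermediate
7 | 1,3,5-trimethyl-1,3,5-triazinane | CN1CN(C)CN(C)C1 | starting material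
8 | N-methylmethanimine | CN=C | intermediate
9 | dimethyl (R)-6-[4-(benzyloxy)-2,6-dimethoxyphenyl]-1-methylpiperidine-3,3-dicarboxylate | CN1CC(C(=O)OC)(C(=O)OC)CC[C@@H]1c1c(OC)cc(OCc2ccccc2)cc1OC | intermediate
10 | (R)-6-[4-(benzyloxy)-2,6-dimethoxyphenyl]-1-methylpiperidine-3,3-dicarboxylic acid | CN1CC(C(=O)O)(C(=O)O)CC[C@@H]1c1c(OC)cc(OCc2ccccc2)cc1OC | intermediate
11 | (3RS,6R)-6-[4-(benzyloxy)-2,6-dimethoxyphenyl]-1-methylpiperidine-3-carboxylic acid | CN1CC(C(=O)O)CC[C@@H]1c1c(OC)cc(OCc2ccccc2)cc1OC | intermediate
12 | 2-thioxopyridin-1(2H)-yl (3RS,6R)-6-[4-(benzyloxy)-2,6-dimethoxyphenyl]-1-methylpiperidine-3-carboxylate | CN1CC(C(=O)On2ccccc2=S)CC[C@@H]1c1c(OC)cc(OCc2ccccc2)cc1OC | intermediate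
13 | (R)-2-[4-(benzyloxy)-2,6-dimethoxyphenyl]-1-methylpiperidine | CN1CCCC[C@@H]1c1c(OC)cc(OCc2ccccc2)cc1OC | intermediate
14 | 1-{6-(benzyloxy)-2,4-dimethoxy-3-[(2R)-1-methylpiperidin-2-yl]phenyl}ethan-1-one | CN1CCCC[C@@H]1c1c(OC)cc(OCc2ccccc2)c(C(C)=O)c1OC | intermediate
15 | 1-{6-hydroxy-2,4-dimethoxy-3-[(2R)-1-methylpiperidin-2-yl]phenyl}ethan-1-one | CN1CCCC[C@@H]1c1c(OC)cc(O)c(C(C)=O)c1OC | intermediate
16 | benzoyl chloride | O=C(Cl)c1ccccc1 | starting material
17 | 2-acetyl-3,5-dimethoxy-4-[(2R)-1-methylpiperidin-2-yl]phenyl benzoate | CN1CCCC[C@@H]1c1c(OC)cc(OC(=O)c2ccccc2)c(C(C)=O)c1OC | intermediate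
18 | 1-{6-hydroxy-2,4-dimethoxy-3-[(2R)-1-methylpiperidin-2-yl]phenyl}-3-phenylpropane-1,3-dione | CN1CCCC[C@@H]1c1c(OC)cc(O)c(C(=O)CC(=O)c2ccccc2)c1OC | intermediate
19 | 5,7-dimethoxy-6-[(2R)-1-methylpiperidin-2-yl]-2-phenyl-4H-chromen-4-one | CN1CCCC[C@@H]1c1c(OC)cc2oc(-c3ccccc3)cc(=O)c2c1OC | intermediate
20 | 5,7-dihydroxy-6-[(2R)-1-methylpiperidin-2-yl]-2-phenyl-4H-chromen-4-one | CN1CCCC[C@@H]1c1c(O)cc2oc(-c3ccccc3)cc(=O)c2c1O | target

**Step count**
Total steps: 12. Longest linear sequence: 11 (steps 1, 2 and 4–12 from compound 1; step 3 is the side branch).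

**Steps most likely to fail**

1. Step 5. The ring-opened ion pair may be trapped before the cyclobutane enantiomers have equilibrated, the very small imine may give poor facial discrimination, the basic aminal may sequester the magnesium catalyst, or the ion pair may lose a proton to a styrenyl malonate. The fallback uses known auxiliary chemistry; it sets out from 2 and comes back at 13. Aldehyde 2 is condensed with (S)-2-methylpropane-2-sulfinamide (Ti(OEt)4, THF) to the (S,E)-N-sulfinyl aldimine F1. 4-Chlorobutylmagnesium bromide is added in CH2Cl2 at −48 °C through the chelated six-membered transition state, which should give the (S)-sulfinyl (1R)-5-chloropentyl sulfinamide F2; should the two ortho methoxy groups reverse this sense, the (R)-sulfinamide is used. KOtBu in THF closes the ring by N-alkylation to the N-sulfinyl piperidine F3. HCl in MeOH at 0 °C removes the auxiliary to give (R)-2-[4-(benzyloxy)-2,6-dimethoxyphenyl]piperidine F4, and reductive methylation (aqueous CH2O, NaBH(OAc)3, ClCH2CH2Cl) gives 13.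

2. Step 8. The Lewis acid may cleave the methoxy group flanked by the new ketone and the piperidinyl carbon, which would scramble which oxygen later closes ring C, and reversible heterolysis of the benzylic C2'–N bond in the boron adduct may erode the configuration. The fallback avoids Lewis acid; it sets out from 13 and comes back at 14. Compound 13, as its trifluoroacetate salt, is brominated with NBS in MeCN at −20 °C to (R)-2-[4-(benzyloxy)-3-bromo-2,6-dimethoxyphenyl]-1-methylpiperidine F5. Bromine–lithium exchange (nBuLi, THF, −78 °C) and acylation of the aryllithium with N-methoxy-N-methylacetamide then give 14.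

3. Step 12. The long exposure to BBr3 at room temperature needed for the C7 ether may cause C2'–N heterolysis or retro-Mannich opening and so loss of enantiomeric purity, or the C7 ether may be cleaved incompletely. The fallback separates the two cleavages; it sets out from 19 and comes back at 20. BCl3 (CH2Cl2, −78 → 0 °C) removes only the chelation-activated C5 methyl group to give 5-hydroxy-7-methoxy-6-[(2R)-1-methylpiperidin-2-yl]-2-phenyl-4H-chromen-4-one F6. The C7 methyl group is then removed by SN2 attack of NaSEt (DMF, 100 °C) under basic conditions, in which nitrogen is neither protonated nor complexed, to give 20.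

**Further compounds**
F1 | step 5 | (S,E)-N-{[4-(benzyloxy)-2,6-dimethoxyphenyl]methylidene}-2-methylpropane-2-sulfinamide | CC(C)(C)[S@](=O)/N=C/c1c(OC)cc(OCc2ccccc2)cc1OC
F2 | step 5 | (S)-N-{(1R)-1-[4-(benzyloxy)-2,6-dimethoxyphenyl]-5-chloropentyl}-2-methylpropane-2-sulfinamide | CC(C)(C)[S@](=O)N[C@H](CCCCCl)c1c(OC)cc(OCc2ccccc2)cc1OC
F3 | step 5 | (2R)-2-[4-(benzyloxy)-2,6-dimethoxyphenyl]-1-[(S)-2-methylpropane-2-sulfinyl]piperidine | CC(C)(C)[S@](=O)N1CCCC[C@@H]1c1c(OC)cc(OCc2ccccc2)cc1OC
F4 | step 5 | (R)-2-[4-(benzyloxy)-2,6-dimethoxyphenyl]piperidine | N1CCCC[C@@H]1c1c(OC)cc(OCc2ccccc2)cc1OC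
F5 | step 8 | (R)-2-[4-(benzyloxy)-3-bromo-2,6-dimethoxyphenyl]-1-methylpiperidine | CN1CCCC[C@@H]1c1c(OC)cc(OCc2ccccc2)c(Br)c1OC
F6 | step 12 | 5-hydroxy-7-methoxy-6-[(2R)-1-methylpiperidin-2-yl]-2-phenyl-4H-chromen-4-one | CN1CCCC[C@@H]1c1c(OC)cc2oc(-c3ccccc3)cc(=O)c2c1O
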